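The readings stem from a simulated flask on assumed constants; the scatter is artificial.

**Late times.** Late in the eta run [L] falls ever more slowly, and the chain length asked for is D over chains begun, so I need to know how far [L] has fallen by the end and how many chains there are.

| flask | L | E | remark | time |
|---|---|---|---|---|
| alpha | 1.5 M | 100 mM | run made earlier |  |
| eta | 1.5 M | 300 mM | run made earlier |  |
| green | 1.5 M | 150 mM |  | 2.5 d |
| ochre | 3.0 M | 150 mM |  | 2.5 d |

- alpha (time / h: D / %): 5.00: 3.4; 12.0: 10.5; 25.0: 28.2; 40.0: 45.1
- eta (time / h: D / %): 10.0: 22.6; 20.0: 49.5; 25.0: 57.4; 40.0: 71.6

(each reading ± 0.5 percentage points)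

* which of the two ends with the longer chains by the average number of monomer units in a chain (chains begun, living or dead) ("neither" if they lie within 10%) (green / ochre / neither)
* average number of monomer units in a chain (chains begun, living or dead) at the end, green
* average number of monomer units in a chain (chains begun, living or dead) at the end, ochre

- the average divides the monomer in chains by the number of chains begun, living and dead together
- candidate steps: L + X -> Q + D; L + Q -> D + Q; D + Q -> L + Q; E <-> X
- the earlier runs do not show the number of chains; that part of a forecast is a guess

**The floor.** In the eta run, two equal steps of 15.0 h gain 35 percentage points of D and then 14 points. If the steps go on shrinking in that ratio, D levels off near 81.4%. So I read a floor for [L] near 0.279 M, my estimate from these readings of the equilibrium monomer concentration.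

**Two ways.** If the pace follows the E charged, then at the same charge of L equal charge of E times time should give equal D. This plain way sets green's 60 h level with eta at 30.0 h, about 62.1%.

Now the test: alpha at 40.0 h should match eta at 13.3 h, about 31.6%, but alpha reads more than that, 45.1%. So the plain way cheats. Eta reaches alpha's last reading at 18.4 h. Equal products then require a lag (induction period), the hours struck off a run before charge times time counts: 7.55 h. With the lag, green stands level with eta at 33.8 h, about 65.7%, which is higher than the plain figure.

**My numbers.** The runs do not show chains, so I guess that each E charged begins one. Green then gives 6.57. I take ochre, with the same E and time, to keep green's share of the gap to the floor, 19.3%. That leaves [L] near 0.803 M and a length of 14.6.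

The forecast says ochre, with 6.7 for green and 15 for ochre, on the ground that “the reaction is reversible”.

**The result.** The flasks give ochre the longer chains: 7.18 for green and 16.6 for ochre. Green ends with D at 68.5% and Q at 0.143 M, less than the 150 mM of E charged. The lag sets green at 1.25 d level with eta at 18.8 h, about 46.2%; green then holds 45.7%.

    L + X → Q + D (k = 0.0640 M⁻¹ min⁻¹)
    L + Q → D + Q, rate k2*[Q]*[L] (k = 0.00620 M⁻¹ min⁻¹)
    D + Q → L + Q, rate k3*[Q] as long as [D] is above zero (k = 0.00240 min⁻¹)
    E ⇌ X (K = 19.0, k = 8.60 × 10⁻⁴ min⁻¹)

**Second flask.** A flask like green but with 0.090 M of E, read at the same time, stands, by the lag, level with eta at 23.3 h, about 54.7%, which gives a length of 9.11 if each E charged has begun a chain. That flask gives D at 57.5%, Q at 0.0858 M and a length of 10.1.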